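**Overview**

- Retrosynthesis: the phenol acetate comes off last. The stilbene is cut at the bond between flavan C8 and the alkene carbon (Mizoroki–Heck), leaving an 8-iodoflavan and an acetoxy vinyl arene. The flavan is cut at C3–C4 and O1–C2 into styrene and the o-quinone methide of an iodinated salicyl alcohol.
- Forward: the vinyl arene is made from 2,6-dimethoxytoluene by C–H borylation/oxidation, ortho-formylation, methylenation and acetylation. 2-Hydroxy-4,6-dimethoxybenzaldehyde is iodinated and reduced, the pyran ring is closed on this piece by the [4+2] reaction with styrene, the halves are joined at C8, and the phenol is unmasked.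
- Stereochemistry: C2 (S), the only stereocentre, is set by the chiral Brønsted acid in the cycloaddition and meets only basic conditions afterwards. The (E) alkene follows from syn-insertion and syn-elimination in the Heck step.
- Enabling feature: the ring O1–C2–C3–C4–C4a–C8a carries a phenyl on C2 and nothing on C3 and C4. C2–C3 is therefore a styrene unit and C4–C4a–C8a–O1 a 2-oxybenzyl unit at the o-quinone methide level. C8, next to C8a, can hold iodine through the ring closure and then becomes the stilbene junction.

Key step: step 7

Remark: the sense of induction of the chiral acid in step 7 cannot be predicted from precedent. It is assumed that a test run shows which catalyst antipode gives the 2S flavan; the iodine atom should allow the absolute configuration to be confirmed by anomalous-dispersion X-ray diffraction.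

**Route**

Step 1
Reactants: 1 2,6-dimethoxytoluene
Product: 3 3,5-dimethoxy-4-methylphenol, via arylboronate 2 (not isolated)
Conditions: [Ir(OMe)(cod)]2 (1.5 mol %), 4,4'-di-tert-butyl-2,2'-bipyridine (3 mol %), HBpin (1.5 equiv), THF, 80 °C; then KHSO5 (as 2KHSO5·KHSO4·K2SO4, 1.1 equiv), acetone–H2O, 0 °C
Reagents that add atoms: potassium peroxymonosulfate KHSO5, [K+].[O-]S(=O)(=O)OO (phenol oxygen); pinacolborane, CC1(C)OBOC1(C)C, supplies only the boryl group of intermediate 2
Why: Iridium-catalysed aromatic C–H borylation is sterically governed and should occur only at C4, the one ring C–H without an ortho substituent, and the one-pot peroxymonosulfate oxidation of the aryl boronate (C–H borylation/oxidation sequence) converts it into the phenol.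

Step 2
Reactants: 3 3,5-dimethoxy-4-methylphenol
Product: 4 6-hydroxy-2,4-dimethoxy-3-methylbenzaldehyde
Conditions: MgCl2 (2 equiv), Et3N (4 equiv), (CH2O)n (6 equiv), MeCN, reflux; 1 M HCl work-up
Reagents that add atoms: paraformaldehyde (as formaldehyde), C=O
Why: The magnesium-phenoxide ortho-formylation with paraformaldehyde (Casnati–Skattebøl reaction) delivers the formyl group only ortho to oxygen, and since the two ortho positions are equivalent and the para position carries the methyl group, a single salicylaldehyde can form.

Step 3
Reactants: 4 6-hydroxy-2,4-dimethoxy-3-methylbenzaldehyde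
Product: 5 3,5-dimethoxy-4-methyl-2-vinylphenol
Conditions: Ph3PCH3Br (3 equiv), KOtBu (3 equiv), THF, 0 °C → rt; pH 7 buffer work-up, short silica plug, used at once
Reagents that add atoms: methyltriphenylphosphonium bromide, C[P+](c1ccccc1)(c1ccccc1)c1ccccc1.[Br-]
Why: Wittig methylenation of unprotected salicylaldehydes with excess methylenetriphenylphosphorane is standard, one equivalent being consumed in forming the phenoxide and the rest olefinating the aldehyde, and the acid-sensitive vinylphenol is carried on without storage.

Step 4
Reactants: 5 3,5-dimethoxy-4-methyl-2-vinylphenol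
Product: 6 3,5-dimethoxy-4-methyl-2-vinylphenyl acetate
Conditions: Ac2O (1.5 equiv), pyridine (3 equiv), DMAP (5 mol %), CH2Cl2, 0 °C → rt
Reagents that add atoms: acetic anhydride, CC(=O)OC(C)=O
Why: DMAP-catalysed O-acetylation masks the acidic phenol and tames the electron-rich vinylphenol, the aryl acetate being the usual phenol protection for acetoxystyrenes in Heck stilbene syntheses.

Step 5
Reactants: 7 2-hydroxy-4,6-dimethoxybenzaldehyde
Product: 8 2-hydroxy-3-iodo-4,6-dimethoxybenzaldehyde
Conditions: NIS (1.05 equiv), CF3CO2H (10 mol %), MeCN, 0 °C → rt, dark
Reagents that add atoms: N-iodosuccinimide, O=C1CCC(=O)N1I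
Why: Electrophilic aromatic iodination should go to C3, ortho to the hydrogen-bonded hydroxyl and para to the 6-methoxyl, because the alternative C5 is flanked by two methoxyl groups and is the more hindered site, in line with the known course of halogenation of 2-hydroxy-4,6-dimethoxyaryl ketones.

Step 6
Reactants: 8 2-hydroxy-3-iodo-4,6-dimethoxybenzaldehyde
Product: 9 2-(hydroxymethyl)-6-iodo-3,5-dimethoxyphenol
Conditions: NaBH4 (1.5 equiv), THF–MeOH, 0 °C; pH 7 phosphate buffer work-up, no chromatography, dried azeotropically and used within hours
Reagents that add atoms: none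
Why: Borohydride reduction of the aldehyde leaves the aryl iodide untouched, and neutral work-up with immediate use avoids premature ionisation of this electron-rich salicyl alcohol.

Step 7
Reactants: 9 2-(hydroxymethyl)-6-iodo-3,5-dimethoxyphenol; 10 styrene
Product: 12 (2S)-8-iodo-5,7-dimethoxy-2-phenylchroman, via o-quinone methide 11 (not isolated)
Conditions: chiral imidodiphosphorimidate (IDPi) Brønsted acid built from two 3,3'-diaryl-BINOL units with N-triflyl groups (antipode that gives 2S, 5 mol %), styrene (5 equiv), 5 Å molecular sieves, toluene, −20 °C, 9 added over several hours; Et3N quench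
Reagents that add atoms: none
Why: Proposed new method: the chiral acid should protonate the benzylic hydroxyl of 9 and, after loss of water, hold o-quinone methide 11 as a hydrogen-bonded contact pair at its carbonyl oxygen; the unsubstituted alkene carbon of styrene then bonds to the exocyclic CH2 while the oxygen collapses onto the phenyl-bearing carbon in a concerted but asynchronous inverse-electron-demand hetero-Diels–Alder event. The closest known reaction types are the racemic thermal or acid-promoted [4+2] addition of o-quinone methides to styrenes, which gives flavans, and chiral phosphoric acid or imidodiphosphorimidate catalysed [4+2] additions of o-quinone methides to activated vinyl arenes; what is new is the combination of a methylene o-quinone methide, plain styrene and enantiocontrol. The dihydropyran ring closes in the [4+2] mode, with C3–C4 formed ahead of O1–C2 inside one ion pair. C2 is the only new stereocentre and is controlled by the catalyst alone, whose anion sits on the very oxygen that bonds to C2 and so shields one face of the styrene alpha carbon. The step needs regioselectivity, secured because positive charge builds up at the benzylic carbon of styrene, which therefore ends on oxygen, and enantiofacial selectivity, secured by the confined chiral pocket. Iodine occupies the more exposed nucleophilic ring carbon of 9, and slow addition into excess styrene at low temperature should keep Friedel–Crafts attack at the remaining C–H between the methoxyls, and acid reopening of the product, in check.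

Step 8
Reactants: 6 3,5-dimethoxy-4-methyl-2-vinylphenyl acetate; 12 (2S)-8-iodo-5,7-dimethoxy-2-phenylchroman
Product: 13 2-[(E)-2-[(2S)-5,7-dimethoxy-2-phenylchroman-8-yl]vinyl]-3,5-dimethoxy-4-methylphenyl acetate
Conditions: Pd(OAc)2 (10 mol %), P(o-tol)3 (20 mol %), Et3N (3 equiv), 6 (1.3 equiv), DMF, 100 °C, argon
Reagents that add atoms: none
Why: In this Mizoroki–Heck reaction, oxidative addition of the aryl iodide to zerovalent palladium, syn-carbopalladation at the terminal vinyl carbon (neutral iodide pathway) and syn-beta-hydride elimination should give the (E)-stilbene, which is also the thermodynamic isomer, while the aryl acetate, the aryl ethers and the benzylic ether stereocentre C2 are inert to Et3N in DMF.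

Step 9
Reactants: 13 2-[(E)-2-[(2S)-5,7-dimethoxy-2-phenylchroman-8-yl]vinyl]-3,5-dimethoxy-4-methylphenyl acetate
Product: 14 2-[(E)-2-[(2S)-5,7-dimethoxy-2-phenylchroman-8-yl]vinyl]-3,5-dimethoxy-4-methylphenol (CNP0000264.1)
Conditions: K2CO3 (0.5 equiv), MeOH–THF, rt, argon; aqueous NH4Cl work-up
Reagents that add atoms: none
Why: Carbonate-catalysed transesterification of the aryl acetate with methanol proceeds at room temperature and touches neither the stilbene, the methyl ethers nor the C2 stereocentre.

**Compound list**

1 | 2,6-dimethoxytoluene | Cc1c(OC)cccc1OC | starting material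
2 | 2-(3,5-dimethoxy-4-methylphenyl)-4,4,5,5-tetramethyl-1,3,2-dioxaborolane | Cc1c(OC)cc(B2OC(C)(C)C(C)(C)O2)cc1OC | intermediate
3 | 3,5-dimethoxy-4-methylphenol | Cc1c(OC)cc(O)cc1OC | intermediate
4 | 6-hydroxy-2,4-dimethoxy-3-methylbenzaldehyde | O=Cc1c(O)cc(OC)c(C)c1OC | intermediate
5 | 3,5-dimethoxy-4-methyl-2-vinylphenol | C=Cc1c(O)cc(OC)c(C)c1OC | intermediate
6 | 3,5-dimethoxy-4-methyl-2-vinylphenyl acetate | C=Cc1c(OC(C)=O)cc(OC)c(C)c1OC | intermediate
7 | 2-hydroxy-4,6-dimethoxybenzaldehyde | O=Cc1c(O)cc(OC)cc1OC | starting material
8 | 2-hydroxy-3-iodo-4,6-dimethoxybenzaldehyde | O=Cc1c(O)c(I)c(OC)cc1OC | intermediate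
9 | 2-(hydroxymethyl)-6-iodo-3,5-dimethoxyphenol | OCc1c(O)c(I)c(OC)cc1OC | intermediate
10 | styrene | C=Cc1ccccc1 | starting material
11 | 2-iodo-3,5-dimethoxy-6-methylenecyclohexa-2,4-dien-1-one (o-quinone methide) | C=C1C(OC)=CC(OC)=C(I)C1=O | intermediate
12 | (2S)-8-iodo-5,7-dimethoxy-2-phenylchroman [(S)-8-iodo-5,7-dimethoxyflavan] | COc1cc(OC)c2c(c1I)O[C@H](c1ccccc1)CC2 | intermediate
13 | 2-[(E)-2-[(2S)-5,7-dimethoxy-2-phenylchroman-8-yl]vinyl]-3,5-dimethoxy-4-methylphenyl acetate | COc1cc(OC(C)=O)c(/C=C/c2c(OC)cc(OC)c3c2O[C@H](c2ccccc2)CC3)c(OC)c1C | intermediate
14 | 2-[(E)-2-[(2S)-5,7-dimethoxy-2-phenylchroman-8-yl]vinyl]-3,5-dimethoxy-4-methylphenol (CNP0000264.1) | COc1cc(O)c(/C=C/c2c(OC)cc(OC)c3c2O[C@H](c2ccccc2)CC3)c(OC)c1C | target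

**Step count**

Total steps: 9. Longest linear sequence: 6 steps (steps 1, 2, 3, 4, 8, 9 from 2,6-dimethoxytoluene); the other branch runs through 5 steps (5, 6, 7, 8, 9).

**Steps most likely to fail**

Step 7 (the proposed new method). Cationic self-alkylation of the quinone methide by a second arene or by the product may outrun the cycloaddition. The ion pair may also give poor facial selectivity with an unactivated styrene, and acid-promoted reopening of the benzylic ether could erode the enantiomeric purity. The fallback uses known chemistry only, sets out from aldehyde 8 and returns at flavan 12. Claisen–Schmidt condensation of 8 with acetophenone (KOH, EtOH–H2O, rt) should give (E)-3-(2-hydroxy-3-iodo-4,6-dimethoxyphenyl)-1-phenylprop-2-en-1-one F1. Noyori–Ikariya transfer hydrogenation with RuCl[(R,R)-TsDPEN](p-cymene) and HCO2Na in MeOH–H2O, which on chalcones saturates the C=C bond and then reduces the ketone enantioselectively, should give (R)-2-(3-hydroxy-3-phenylpropyl)-6-iodo-3,5-dimethoxyphenol F2. Intramolecular Mitsunobu etherification (PPh3, DIAD, THF, 0 °C) then forms the O1–C2 bond with inversion and delivers 12 with the S configuration.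

Step 8. Migratory insertion between two doubly ortho-substituted partners may be so slow that protodeiodination and catalyst decomposition take over. The fallback sets out from vinyl arene 6 and returns at target 14, with the alkene geometry fixed before the coupling. Cross-metathesis of 6 with 4,4,5,5-tetramethyl-2-vinyl-1,3,2-dioxaborolane (second-generation Hoveyda–Grubbs catalyst, CH2Cl2, 40 °C) should give 3,5-dimethoxy-4-methyl-2-[(E)-2-(4,4,5,5-tetramethyl-1,3,2-dioxaborolan-2-yl)vinyl]phenyl acetate F3. Suzuki–Miyaura coupling of F3 with iodide 12 (Pd(OAc)2, SPhos, K3PO4, dioxane–H2O, 80 °C) should form the same C8–alkene bond. The aqueous base is expected to cleave the acetate in the same flask (completed with K2CO3/MeOH before work-up if needed), so the sequence arrives directly at 14.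

Step 6. The electron-rich salicyl alcohol may ionise and self-condense during work-up and concentration before it reaches the cycloaddition. The fallback sets out from aldehyde 8 and returns at o-quinone methide 11, and hence 12, by replacing the labile alcohol with a storable precursor. After NaBH4 reduction in MeOH, pyridinium p-toluenesulfonate is added to the same flask so that the benzylic alcohol is solvolysed in the large excess of methanol to 2-iodo-3,5-dimethoxy-6-(methoxymethyl)phenol F4, which should tolerate chromatography and storage. Under the chiral acid of step 7, F4 should lose methanol to give 11 and continue as in the main route.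

**Further compounds**

F1 | step 7 | (E)-3-(2-hydroxy-3-iodo-4,6-dimethoxyphenyl)-1-phenylprop-2-en-1-one | O=C(/C=C/c1c(O)c(I)c(OC)cc1OC)c1ccccc1
F2 | step 7 | (R)-2-(3-hydroxy-3-phenylpropyl)-6-iodo-3,5-dimethoxyphenol | O[C@@H](c1ccccc1)CCc1c(O)c(I)c(OC)cc1OC
F3 | step 8 | 3,5-dimethoxy-4-methyl-2-[(E)-2-(4,4,5,5-tetramethyl-1,3,2-dioxaborolan-2-yl)vinyl]phenyl acetate | CC(=O)Oc1cc(OC)c(C)c(OC)c1/C=C/B1OC(C)(C)C(C)(C)O1
F4 | step 6 | 2-iodo-3,5-dimethoxy-6-(methoxymethyl)phenol | COCc1c(O)c(I)c(OC)cc1OC
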